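**Retrosynthetic overview**
- The target is the all-trans 1-aryl-2,3-dimethyltetralin (1R,2R,3S); both arenes are bought, so only the saturated ring is built.
- The two methyl groups are read as protonated C–Zr bonds: target ⇐ benzo-fused zirconabicycle (zirconacyclopentane fused across C2–C3 of the new cyclohexane).
- Key step: zirconocene-mediated reductive bicyclisation of a 1,7-diene (ortho-allyl arene carrying a 1-arylallyl group). It forms the C2–C3 bond, the carbocycle and the metallacycle together; C2 and C3 follow from C1.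
- The diene's only stereocentre (C1, a diarylmethine) ⇐ copper-catalysed enantioselective SN2' arylation of (E)-3,4-dimethoxycinnamyl bromide with a 2-allyl-4,5-dimethoxyphenyl Grignard reagent.
- Aryl bromide ⇐ methyl eugenol (ring bromination); cinnamyl bromide ⇐ veratraldehyde (vinyl Grignard, then PBr3 with allylic transposition). Ring order: cyclohexane and zirconacycle form together in the last step, and the metallacycle is cleaved by acid in the same flask.

Assumption: in step 4 the (4S,5S) antipode of the imidazolinium NHC precursor is taken to give the R product; the sense is checked on the first run and the mirror-image ligand is used if it is the opposite.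

**Route**

Step 1
Reactants: 1 methyl eugenol (4-allyl-1,2-dimethoxybenzene)
Product: 2 1-allyl-2-bromo-4,5-dimethoxybenzene
Conditions: NBS (1.05 equiv), MeCN, 0 °C → rt, dark
Reagents that add atoms: N-bromosuccinimide, O=C1CCC(=O)N1Br
Why: Electrophilic aromatic bromination (SEAr): the free ring position para to a methoxy group and next to the allyl chain is the most activated site, and under polar, initiator-free conditions the electron-rich ring reacts much faster than the isolated terminal alkene.

Step 2
Reactants: 3 veratraldehyde (3,4-dimethoxybenzaldehyde)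
Product: 4 rac-1-(3,4-dimethoxyphenyl)prop-2-en-1-ol
Conditions: CH2=CHMgBr (1.2 equiv), THF, 0 °C; then H2O
Reagents that add atoms: vinylmagnesium bromide, C=C[Mg]Br
Why: Grignard 1,2-addition to an aromatic aldehyde; the carbinol centre is left racemic because it is erased in step 3.

Step 3
Reactants: 4 rac-1-(3,4-dimethoxyphenyl)prop-2-en-1-ol
Product: 5 (E)-4-(3-bromoprop-1-en-1-yl)-1,2-dimethoxybenzene (3,4-dimethoxycinnamyl bromide)
Conditions: PBr3 (0.4 equiv), Et2O, −10 → 0 °C; used crude at once
Reagents that add atoms: phosphorus tribromide, BrP(Br)Br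
Why: Bromination of an aryl vinyl carbinol with allylic transposition (SN1'/SN2' through the aryl-stabilised allyl cation) gives the conjugated linear E bromide as the thermodynamic product.

Step 4
Reactants: 2 1-allyl-2-bromo-4,5-dimethoxybenzene; 5 (E)-4-(3-bromoprop-1-en-1-yl)-1,2-dimethoxybenzene
Product: 7 1-[(1R)-1-(3,4-dimethoxyphenyl)prop-2-en-1-yl]-4,5-dimethoxy-2-(prop-2-en-1-yl)benzene, via arylmagnesium bromide 6 (not isolated)
Conditions: 2, Mg, Et2O, reflux; then 5, monovalent copper thiophene-2-carboxylate (CuTC, 2 mol%), C2-symmetric (4S,5S)-4,5-diphenyl-1,3-bis(arylmethyl)imidazolinium chloride (NHC precursor, 3 mol%), CH2Cl2, −78 °C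
Reagents that add atoms: none
Why: Copper-catalysed enantioselective allylic arylation (γ-selective SN2' of a cinnamyl bromide with an aryl Grignard reagent under a chiral NHC–copper catalyst): anti oxidative addition gives a trivalent copper γ-σ-allyl species that reductively eliminates before allyl equilibration, so the diarylmethine centre C1 is set as R by the ligand.

Step 5
Reactants: 7 1-[(1R)-1-(3,4-dimethoxyphenyl)prop-2-en-1-yl]-4,5-dimethoxy-2-(prop-2-en-1-yl)benzene
Product: 9 (1R,2R,3S)-1-(3,4-dimethoxyphenyl)-6,7-dimethoxy-2,3-dimethyl-1,2,3,4-tetrahydronaphthalene, via zirconabicycle 8 (not isolated)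
Conditions: Cp2ZrCl2 (1.25 equiv), n-BuLi (2.4 equiv), THF, −78 °C, 1 h; 7 (0.05 M), −78 °C → rt, 3 h; 60 °C, 2 h; then 3 M HCl, 0 °C
Reagents that add atoms: none
Why: Zirconocene-mediated reductive diene bicyclisation (Negishi-type oxidative cyclometallation of the 1,7-diene on divalent zirconium) closes the cyclohexane ring and the zirconacyclopentane in one operation; because metallacycle formation is reversible (β-carbon–carbon cleavage), warming should let it settle in the all-equatorial form with the two CH2–Zr arms trans to each other and the C2 arm trans to the fixed C1 aryl group, and protonolysis of both C–Zr bonds with retention turns the arms into the C2 (R) and C3 (S) methyl groups.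

**Compound list**
1 | methyl eugenol (4-allyl-1,2-dimethoxybenzene) | COc1ccc(CC=C)cc1OC | starting material
2 | 1-allyl-2-bromo-4,5-dimethoxybenzene | C=CCc1cc(OC)c(OC)cc1Br | intermediate
3 | veratraldehyde (3,4-dimethoxybenzaldehyde) | COc1ccc(C=O)cc1OC | starting material
4 | rac-1-(3,4-dimethoxyphenyl)prop-2-en-1-ol (racemic, no stereodescriptor) | COc1ccc(C(O)C=C)cc1OC | intermediate
5 | (E)-4-(3-bromoprop-1-en-1-yl)-1,2-dimethoxybenzene | COc1ccc(/C=C/CBr)cc1OC | intermediate
6 | (2-allyl-4,5-dimethoxyphenyl)magnesium bromide | C=CCc1cc(OC)c(OC)cc1[Mg]Br | intermediate (not isolated)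
7 | 1-[(1R)-1-(3,4-dimethoxyphenyl)prop-2-en-1-yl]-4,5-dimethoxy-2-(prop-2-en-1-yl)benzene | COc1ccc([C@@H](C=C)c2cc(OC)c(OC)cc2CC=C)cc1OC | intermediate
8 | all-trans zirconabicycle: bis(cyclopentadienyl)zirconacyclopentane fused across C2–C3 of (1R)-1-(3,4-dimethoxyphenyl)-6,7-dimethoxytetralin, C2 arm trans to the aryl group, C3 arm trans to the C2 arm (η5-Cp rings written σ-bonded in the SMILES) | COc1ccc([C@@H]2c3cc(OC)c(OC)cc3C[C@H](C4)[C@H]2C[Zr]4(C5C=CC=C5)C5C=CC=C5)cc1OC | intermediate (not isolated)
9 | (1R,2R,3S)-1-(3,4-dimethoxyphenyl)-6,7-dimethoxy-2,3-dimethyl-1,2,3,4-tetrahydronaphthalene | COc1ccc([C@@H]2c3cc(OC)c(OC)cc3C[C@H](C)[C@H]2C)cc1OC | target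

**Totals**
Total step count: 5. Longest linear sequence: 4 steps (3 → 4 → 5 → 7 → 9).

**Three steps most likely to fail**

Step 5 (key step). Risks: low-valent zirconium may isomerise the doubly benzylic, allylic C1–H unit, which would erase C1. A 1,7-diene may give a cis-fused zirconacycle kinetically, and the trans preference after warming is an expectation for this benzo-fused substrate, not an established result. The preference between the two trans-fused arrangements relative to C1 may also be modest. Fallback, setting out from 7 and coming back to the route at 9: 7 is cyclised by palladium-catalysed diene cyclisation/hydrosilylation with [(1,10-phenanthroline)Pd(CH3)(OEt2)][B(3,5-(CF3)2C6H3)4] (5 mol%) and HSiMe2OSiMe3 in CH2Cl2 at 0 °C. Silylpalladation of the less hindered allyl arm, 6-exo carbopalladation of the vinyl group and Si–H cleavage should give the trans,trans silane (1R,2S,3S)-1-(3,4-dimethoxyphenyl)-6,7-dimethoxy-2-methyl-3-[(1,1,3,3,3-pentamethyldisiloxanyl)methyl]-1,2,3,4-tetrahydronaphthalene F1. Tamao oxidation (KF, KHCO3, H2O2, THF–MeOH) gives [(2S,3S,4R)-4-(3,4-dimethoxyphenyl)-6,7-dimethoxy-3-methyl-1,2,3,4-tetrahydronaphthalen-2-yl]methanol F2. TsCl in pyridine gives [(2S,3S,4R)-4-(3,4-dimethoxyphenyl)-6,7-dimethoxy-3-methyl-1,2,3,4-tetrahydronaphthalen-2-yl]methyl 4-methylbenzenesulfonate F3, and LiBHEt3 (THF, 0 °C) reduces the tosylate to the second methyl group, giving 9. The minor silylation regioisomer converges on 9 through the same operations.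

Step 4. Risks: the ortho-allyl group on the Grignard reagent may lower γ-selectivity or enantioselectivity, and the electron-rich bromide 5 may react by an uncatalysed pathway. Fallback, setting out from 4 and 6 and coming back at 7: 4 is converted with Boc2O and DMAP into rac-tert-butyl 1-(3,4-dimethoxyphenyl)prop-2-en-1-yl carbonate F4, and 6 is transmetallated with ZnBr2 to (2-allyl-4,5-dimethoxyphenyl)zinc bromide F5. The two are joined by iridium-catalysed enantioconvergent, branched-selective allylic substitution ([Ir(cod)Cl]2, chiral phosphoramidite–olefin ligand, THF, rt). Here regio- and enantiocontrol come from attack on a trivalent iridium π-allyl instead of a copper SN2' event, and bromide 5 is bypassed.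

Step 3. Risk: the electron-rich cinnamyl bromide 5 ionises easily and may decompose or oligomerise before use. Fallback, setting out from 3 and coming back at 7: Horner–Wadsworth–Emmons olefination of 3 with triethyl phosphonoacetate (NaH, THF) gives ethyl (E)-3-(3,4-dimethoxyphenyl)prop-2-enoate F6. Reduction with i-Bu2AlH (CH2Cl2, −78 °C) gives (E)-3-(3,4-dimethoxyphenyl)prop-2-en-1-ol F7, and ClP(O)(OEt)2 with Et3N and DMAP gives the bench-stable diethyl (E)-3-(3,4-dimethoxyphenyl)prop-2-en-1-yl phosphate F8. F8 replaces 5 as the electrophile in the copper-catalysed SN2' arylation with 6 and gives 7.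

**Further compounds**
F1 | step 5 | (1R,2S,3S)-1-(3,4-dimethoxyphenyl)-6,7-dimethoxy-2-methyl-3-[(1,1,3,3,3-pentamethyldisiloxanyl)methyl]-1,2,3,4-tetrahydronaphthalene | COc1ccc([C@@H]2c3cc(OC)c(OC)cc3C[C@H](C[Si](C)(C)O[Si](C)(C)C)[C@H]2C)cc1OC
F2 | step 5 | [(2S,3S,4R)-4-(3,4-dimethoxyphenyl)-6,7-dimethoxy-3-methyl-1,2,3,4-tetrahydronaphthalen-2-yl]methanol | COc1ccc([C@@H]2c3cc(OC)c(OC)cc3C[C@H](CO)[C@H]2C)cc1OC
F3 | step 5 | [(2S,3S,4R)-4-(3,4-dimethoxyphenyl)-6,7-dimethoxy-3-methyl-1,2,3,4-tetrahydronaphthalen-2-yl]methyl 4-methylbenzenesulfonate | COc1ccc([C@@H]2c3cc(OC)c(OC)cc3C[C@H](COS(=O)(=O)c4ccc(C)cc4)[C@H]2C)cc1OC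
F4 | step 4 | rac-tert-butyl 1-(3,4-dimethoxyphenyl)prop-2-en-1-yl carbonate | COc1ccc(C(OC(=O)OC(C)(C)C)C=C)cc1OC
F5 | step 4 | (2-allyl-4,5-dimethoxyphenyl)zinc bromide | C=CCc1cc(OC)c(OC)cc1[Zn]Br
F6 | step 3 | ethyl (E)-3-(3,4-dimethoxyphenyl)prop-2-enoate | CCOC(=O)/C=C/c1ccc(OC)c(OC)c1
F7 | step 3 | (E)-3-(3,4-dimethoxyphenyl)prop-2-en-1-ol | OC/C=C/c1ccc(OC)c(OC)c1
F8 | step 3 | diethyl (E)-3-(3,4-dimethoxyphenyl)prop-2-en-1-yl phosphate | CCOP(=O)(OCC)OC/C=C/c1ccc(OC)c(OC)c1
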